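**Retrosynthetic overview**
1. Target 14 is C2-symmetric: two identical cyclohexenols joined at ring C4 by an (E,E)-buta-1,3-diene. Both ring C3=C4 bonds are cut at once, by a two-directional ring-closing metathesis, back to the acyclic hexaene 12.
2. Enabling feature: in each ring the olefinic C3–H sits on the quaternary C2 and the olefinic C4 is the terminus of the tetraene. The retron is therefore a vinyl group on a quaternary carbon (no allylic hydrogen, so it cannot isomerise) and the methylidene of a 2-substituted 1,3-diene, placed for six-ring closure.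
3. 12 comes from oxidative homocoupling of dienylstannane 10, itself from Stille coupling of vinyl bromide 8 with distannane 9.
4. 8 comes from Shi epoxidation of 7. 7 comes from phosphoric-acid-catalysed γ-allylboration of aldehyde 5 with geranyl boronate 2, which sets the quaternary carbon and the carbinol together and leaves the vinyl group for the ring closure.
5. Ring order: the oxirane is made first on the monomer (step 5); the two cyclohexene rings are made last and together (step 8).

Key step: step 8

Remark: both halves of the target carry the same descriptors (carbinol R, quaternary carbon S, oxirane R), so one monomer serves both halves; the (S)-phosphoric acid is specified on the premise that the (R)-acid directs allyl transfer to the Re face of aldehydes.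

Step 1
Reactants: 1 geranyl chloride
Product: 2 geranyl pinacol boronate, 2-[(2E)-3,7-dimethylocta-2,6-dien-1-yl]-4,4,5,5-tetramethyl-1,3,2-dioxaborolane
Conditions: B2pin2 (1.1 equiv), Pd2(dba)3 (1 mol %), THF, 60 °C
Reagents that add atoms: bis(pinacolato)diboron, CC1(C)OB(OC1(C)C)B1OC(C)(C)C(C)(C)O1
Why: Allylic borylation under zerovalent-palladium catalysis (π-allyl formation, transmetalation with the diboron, C–B reductive elimination at the CH2 terminus) should give the linear boronate with the E olefin of 1 retained, and this geometry fixes the later relative configuration.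

Step 2
Reactants: 3 pent-4-yn-1-ol
Product: 4 4-bromopent-4-en-1-ol
Conditions: HBr (g), Et4NBr, CH2Cl2, 0 to 40 °C
Reagents that add atoms: hydrogen bromide, Br
Why: Markovnikov hydrobromination of the terminal alkyne by the hydrogen dibromide salt should stop at the 2-bromoalkene, because the vinyl bromide is deactivated towards a second addition.

Step 3
Reactants: 4 4-bromopent-4-en-1-ol
Product: 5 4-bromopent-4-enal
Conditions: PhI(OAc)2 (1.1 equiv), TEMPO (10 mol %), CH2Cl2, 23 °C
Reagents that add atoms: none
Why: Nitroxyl-catalysed oxidation should take the primary alcohol to the aldehyde without over-oxidation and without touching the vinyl bromide.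

Step 4
Reactants: 5 4-bromopent-4-enal; 2 geranyl pinacol boronate
Product: 7 (5R,6S)-2-bromo-6-ethenyl-6,10-dimethylundeca-1,9-dien-5-ol, via pinacol borate ester 6 (not isolated)
Conditions: (S)-TRIP [(S)-3,3'-bis(2,4,6-triisopropylphenyl)-1,1'-binaphthyl-2,2'-diyl hydrogen phosphate] (5 mol %), 4 Å molecular sieves, toluene, −30 to 0 °C; aq. NaHCO3 work-up
Reagents that add atoms: none
Why: Chiral phosphoric acid-catalysed allylboration through a closed chair transition state, in which γ-attack of the E boronate places the homoprenyl chain equatorial and the methyl axial (fixing 6S relative to the carbinol) while the (S)-acid should expose the Si face of 5 and so set 5R.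

Step 5
Reactants: 7 (5R,6S)-2-bromo-6-ethenyl-6,10-dimethylundeca-1,9-dien-5-ol
Product: 8 (5R,6S)-2-bromo-6-{2-[(2R)-3,3-dimethyloxiran-2-yl]ethyl}-6-methylocta-1,7-dien-5-ol
Conditions: D-fructose-derived ketone catalyst (1,2:4,5-di-O-isopropylidene-β-D-erythro-2,3-hexodiulo-2,6-pyranose, 0.3 equiv), KHSO5 (as Oxone, 2KHSO5·KHSO4·K2SO4), K2CO3, Bu4NHSO4, Na2B4O7/Na2EDTA buffer, MeCN–CH2(OMe)2–H2O, 0 °C
Reagents that add atoms: potassium peroxymonosulfate, [K+].[O-]S(=O)(=O)OO
Why: Shi epoxidation, in which the chiral dioxirane should attack only the electron-rich trisubstituted olefin (the vinyl and bromovinyl groups are too electron-poor or hindered) through a spiro transition state that gives the (R)-oxirane under catalyst control, independent of the distant stereocentres.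

Step 6
Reactants: 8 (5R,6S)-2-bromo-6-{2-[(2R)-3,3-dimethyloxiran-2-yl]ethyl}-6-methylocta-1,7-dien-5-ol; 9 (E)-1,2-bis(tributylstannyl)ethene (3 equiv)
Product: 10 (1E,6R,7S)-7-{2-[(2R)-3,3-dimethyloxiran-2-yl]ethyl}-7-methyl-3-methylidene-1-(tributylstannyl)nona-1,8-dien-6-ol
Conditions: Pd(PPh3)4 (5 mol %), CuI (10 mol %), CsF (2 equiv), DMF, 45 °C
Reagents that add atoms: none
Why: Stille coupling (oxidative addition of zerovalent palladium to the C–Br bond, CuI/fluoride-assisted transmetalation, reductive elimination) with excess distannane should give mono-coupling with the E geometry retained, leaving the second tin for the dimerisation.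

Step 7
Reactants: 10 (1E,6R,7S)-7-{2-[(2R)-3,3-dimethyloxiran-2-yl]ethyl}-7-methyl-3-methylidene-1-(tributylstannyl)nona-1,8-dien-6-ol (2 equiv)
Product: 12 (3S,4R,8E,10E,15R,16S)-3,16-bis{2-[(2R)-3,3-dimethyloxiran-2-yl]ethyl}-3,16-dimethyl-7,12-dimethylideneoctadeca-1,8,10,17-tetraene-4,15-diol, via dienylcopper 11 (not isolated)
Conditions: CuCl (5 equiv), DMF, 23 °C, argon, dark; aq. NH3/NH4Cl work-up
Reagents that add atoms: none
Why: Tin-to-copper transmetalation followed by oxidative homocoupling of the alkenylcopper (CuCl-mediated alkenylstannane dimerisation) joins the two metal-bearing sp2 carbons with retention, so the new central diene should be E,E.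

Step 8
Reactants: 12 (3S,4R,8E,10E,15R,16S)-3,16-bis{2-[(2R)-3,3-dimethyloxiran-2-yl]ethyl}-3,16-dimethyl-7,12-dimethylideneoctadeca-1,8,10,17-tetraene-4,15-diol
Product: 14 CNP0229121.4, (1R,1'R,2S,2'S)-4,4'-[(1E,3E)-buta-1,3-diene-1,4-diyl]bis(2-{2-[(2R)-3,3-dimethyloxiran-2-yl]ethyl}-2-methylcyclohex-3-en-1-ol), via mono-cyclised triene 13 (not isolated)
Conditions: second-generation Hoveyda–Grubbs catalyst (2 × 7.5 mol %), 1,4-benzoquinone (20 mol %), CH2Cl2 (0.002 M), 40 °C, argon sparge
Reagents that add atoms: none
Why: The ruthenium alkylidene should initiate at the only monosubstituted olefin, the vinyl group on the quaternary carbon, add across the methylidene of the 2-substituted diene, and release the trisubstituted ring olefin and Ru=CH2 by cycloreversion; loss of ethene and repetition on the second half via 13 completes the two-directional closure. The closest known reaction type is ring-closing metathesis of a terminal olefin onto the 1,1-disubstituted terminus of a 1,3-diene to give a 1-alkenylcyclohexene. Each cyclohexene closes in the same mode, as a six-membered carbocycle formed between the vinyl CH and the methylidene-bearing carbon, helped by the gem-dialkyl effect of the adjacent quaternary carbon. No stereocentre is created: the ring olefin can only be cis within the six-membered ring, and the E,E diene, the four ring stereocentres and the two oxiranes are not touched, so no protecting group is needed. The selectivity required is site selectivity for the methylidene over the internal E-disubstituted diene bonds, where attack would give a seven-membered ring and cut the chain; faster six-ring closure, the conjugation and substitution of the internal bonds, and high dilution should secure it. The quaternary carbon also leaves no allylic hydrogen next to the vinyl group, so olefin migration before closure is excluded.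

**Compound list**
1 | geranyl chloride, (2E)-1-chloro-3,7-dimethylocta-2,6-diene | CC(C)=CCC/C(C)=C/CCl | starting material
2 | geranyl pinacol boronate, 2-[(2E)-3,7-dimethylocta-2,6-dien-1-yl]-4,4,5,5-tetramethyl-1,3,2-dioxaborolane | CC(C)=CCC/C(C)=C/CB1OC(C)(C)C(C)(C)O1 | intermediate
3 | pent-4-yn-1-ol | OCCCC#C | starting material
4 | 4-bromopent-4-en-1-ol | OCCCC(Br)=C | intermediate
5 | 4-bromopent-4-enal | O=CCCC(Br)=C | intermediate
6 | 2-{[(5R,6S)-2-bromo-6-ethenyl-6,10-dimethylundeca-1,9-dien-5-yl]oxy}-4,4,5,5-tetramethyl-1,3,2-dioxaborolane | C=C[C@](C)(CCC=C(C)C)[C@H](OB1OC(C)(C)C(C)(C)O1)CCC(Br)=C | intermediate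
7 | (5R,6S)-2-bromo-6-ethenyl-6,10-dimethylundeca-1,9-dien-5-ol | C=C[C@](C)(CCC=C(C)C)[C@H](O)CCC(Br)=C | intermediate
8 | (5R,6S)-2-bromo-6-{2-[(2R)-3,3-dimethyloxiran-2-yl]ethyl}-6-methylocta-1,7-dien-5-ol | C=C[C@](C)(CC[C@H]1OC1(C)C)[C@H](O)CCC(Br)=C | intermediate
9 | (E)-1,2-bis(tributylstannyl)ethene | CCCC[Sn](CCCC)(CCCC)/C=C/[Sn](CCCC)(CCCC)CCCC | starting material
10 | (1E,6R,7S)-7-{2-[(2R)-3,3-dimethyloxiran-2-yl]ethyl}-7-methyl-3-methylidene-1-(tributylstannyl)nona-1,8-dien-6-ol | C=C[C@](C)(CC[C@H]1OC1(C)C)[C@H](O)CCC(=C)/C=C/[Sn](CCCC)(CCCC)CCCC | intermediate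
11 | [(1E,6R,7S)-7-{2-[(2R)-3,3-dimethyloxiran-2-yl]ethyl}-6-hydroxy-7-methyl-3-methylidenenona-1,8-dien-1-yl]copper | C=C[C@](C)(CC[C@H]1OC1(C)C)[C@H](O)CCC(=C)/C=C/[Cu] | intermediate
12 | (3S,4R,8E,10E,15R,16S)-3,16-bis{2-[(2R)-3,3-dimethyloxiran-2-yl]ethyl}-3,16-dimethyl-7,12-dimethylideneoctadeca-1,8,10,17-tetraene-4,15-diol | C=C[C@](C)(CC[C@H]1OC1(C)C)[C@H](O)CCC(=C)/C=C/C=C/C(=C)CC[C@@H](O)[C@@](C)(CC[C@H]1OC1(C)C)C=C | intermediate
13 | (1R,2S)-4-[(1E,3E,8R,9S)-9-{2-[(2R)-3,3-dimethyloxiran-2-yl]ethyl}-8-hydroxy-9-methyl-5-methylideneundeca-1,3,10-trien-1-yl]-2-{2-[(2R)-3,3-dimethyloxiran-2-yl]ethyl}-2-methylcyclohex-3-en-1-ol | C=C[C@](C)(CC[C@H]1OC1(C)C)[C@H](O)CCC(=C)/C=C/C=C/C1=C[C@](C)(CC[C@H]2OC2(C)C)[C@H](O)CC1 | intermediate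
14 | CNP0229121.4, (1R,1'R,2S,2'S)-4,4'-[(1E,3E)-buta-1,3-diene-1,4-diyl]bis(2-{2-[(2R)-3,3-dimethyloxiran-2-yl]ethyl}-2-methylcyclohex-3-en-1-ol) | CC1(C)O[C@@H]1CC[C@@]1(C)C=C(/C=C/C=C/C2=C[C@](C)(CC[C@H]3OC3(C)C)[C@H](O)CC2)CC[C@H]1O | target

**Step count and risks**
Total steps: 8. Longest linear sequence: 7 steps (3 → 4 → 5 → 7 → 8 → 10 → 12 → 14); step 1 is the side branch.

Most likely to fail, step 8: the ruthenium carbene may engage the internal double bonds of the conjugated tetraene, leading to chain scission or oligomerisation, or the reaction may stall after the first closure. The fallback sets out from 10 and closes the ring before the tetraene exists. Ring-closing metathesis of 10 alone (second-generation Hoveyda–Grubbs catalyst, CH2Cl2, 40 °C) acts on a substrate whose only internal olefin is shielded by tin, and should give tributyl{(E)-2-[(3S,4R)-3-{2-[(2R)-3,3-dimethyloxiran-2-yl]ethyl}-4-hydroxy-3-methylcyclohex-1-en-1-yl]ethenyl}stannane F1. Treatment of F1 with CuCl in DMF would pass through the corresponding alkenylcopper F2, whose oxidative homocoupling makes the central diene last and returns to the route at 14.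

Second, step 4: turnover may be slow and facial selectivity insufficient, because the γ,γ-disubstituted boronate is hindered and the aldehyde is aliphatic and enolisable. The fallback sets out from 1 and 5 and replaces the boron/Brønsted-acid manifold by a catalytic asymmetric Nozaki–Hiyama allylation. The conditions would be nickel-free CrCl3 (10 mol %), a chiral carbazole-linked bis(oxazoline) ligand (the antipode that delivers the 5R,6S isomer), Mn powder, Me3SiCl and Et3N in THF at 0 °C. The E-allylchromium formed from 1 should add through a chair transition state with the larger γ-substituent equatorial, giving the same relative configuration as the silyl ether {[(5R,6S)-2-bromo-6-ethenyl-6,10-dimethylundeca-1,9-dien-5-yl]oxy}trimethylsilane F3; the vinyl bromide is inert to divalent chromium without nickel. Methanolysis (K2CO3, MeOH) returns to the route at 7.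

Third, step 7: tin-to-copper exchange of the tributylstannane may be slow, with competing protodestannylation, or chloride may open the oxiranes. The fallback sets out from 10 and turns the homocoupling into a cross-coupling. Half of 10 is iododestannylated (I2, NaHCO3, CH2Cl2, 0 °C) to (1E,6R,7S)-7-{2-[(2R)-3,3-dimethyloxiran-2-yl]ethyl}-1-iodo-7-methyl-3-methylidenenona-1,8-dien-6-ol F4. Stille coupling of F4 with the other half of 10 (PdCl2(MeCN)2, DMF, 23 °C) returns to the route at 12.

Further compounds
F1 | step 8 | tributyl{(E)-2-[(3S,4R)-3-{2-[(2R)-3,3-dimethyloxiran-2-yl]ethyl}-4-hydroxy-3-methylcyclohex-1-en-1-yl]ethenyl}stannane | CCCC[Sn](CCCC)(CCCC)/C=C/C1=C[C@](C)(CC[C@H]2OC2(C)C)[C@H](O)CC1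
F2 | step 8 | {(E)-2-[(3S,4R)-3-{2-[(2R)-3,3-dimethyloxiran-2-yl]ethyl}-4-hydroxy-3-methylcyclohex-1-en-1-yl]ethenyl}copper | [Cu]/C=C/C1=C[C@](C)(CC[C@H]2OC2(C)C)[C@H](O)CC1
F3 | step 4 | {[(5R,6S)-2-bromo-6-ethenyl-6,10-dimethylundeca-1,9-dien-5-yl]oxy}trimethylsilane | C=C[C@](C)(CCC=C(C)C)[C@H](O[Si](C)(C)C)CCC(Br)=C
F4 | step 7 | (1E,6R,7S)-7-{2-[(2R)-3,3-dimethyloxiran-2-yl]ethyl}-1-iodo-7-methyl-3-methylidenenona-1,8-dien-6-ol | C=C[C@](C)(CC[C@H]1OC1(C)C)[C@H](O)CCC(=C)/C=C/I
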